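**Strategy.** Ring A is cut across C4–C5 and C1–C6. Its C1(CO2H)–C2(OMe)–C3(side chain)–C4(H) segment is carried by C3–C6 of a 4-methoxy-2-pyrone-3-carboxylate that already holds the silylated (S)-diol side chain at C5. Its C5(H)–C6(O-aryl) pair is carried by a terminal ynol ether of the ring B phenol. One thermal operation, an inverse-demand [4+2] addition followed by loss of CO2, closes ring A, turns the ynol ether into the diaryl ether and places ester, methoxy group, side chain and aryloxy group without any oxidation. All protecting groups on both partners are fluoride-labile, so one fluoride treatment releases the target.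

Key step: step 15

Remark: the carbinol carbon is read as (S) from the SMILES and keeps its spatial arrangement throughout (in 12 the descriptor reads R only because the priority order changes); 2-hydroxy-3-methoxy-5-methylbenzaldehyde is taken as purchasable.

Design choices: the ring B phenol is masked as a 2-(trimethylsilyl)ethoxymethyl (SEM) ether, because a silyl ether on a catechol oxygen would migrate to the neighbouring phenoxide during vinyl ether formation. The acid is carried as a 2-(trimethylsilyl)ethyl ester, because a benzoate flanked by two ortho oxygen substituents resists ordinary saponification.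

Abbreviation: TBS = tert-butyldimethylsilyl.

**Pyrone fragment**

Step 1
Reactants: 1 methyl acetoacetate; 2 acetone
Product: 3 methyl 5-hydroxy-5-methyl-3-oxohexanoate
Conditions: NaH, THF, 0 °C; n-BuLi, 0 °C; 2, −78 °C; AcOH quench at −78 °C
Reagents that add atoms: none
Why: Double deprotonation makes the terminal carbon of the acetoacetate its most nucleophilic site, which adds to acetone at low temperature before retro-aldol cleavage can compete (acetoacetate dianion aldol addition).

Step 2
Reactants: 3 methyl 5-hydroxy-5-methyl-3-oxohexanoate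
Product: 4 methyl (3S)-3,5-dihydroxy-5-methylhexanoate
Conditions: H2 (50 bar), RuCl2[(S)-BINAP] (0.5 mol%), MeOH, 30 °C
Reagents that add atoms: none
Why: Noyori asymmetric hydrogenation of a beta-keto ester, in which the ketone is reduced inside the ester-chelated ruthenium hydride complex and the (S)-BINAP ligand directs hydride to the face that gives the (3S)-carbinol, the hindered tertiary hydroxyl being the weaker directing group.

Step 3
Reactants: 4 methyl (3S)-3,5-dihydroxy-5-methylhexanoate
Product: 5 methyl (3S)-3,5-bis(tert-butyldimethylsilyloxy)-5-methylhexanoate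
Conditions: TBSOTf (2.6 equiv), 2,6-lutidine, CH2Cl2, −78 → 0 °C
Reagents that add atoms: tert-butyldimethylsilyl trifluoromethanesulfonate, CC(C)(C)[Si](C)(C)OS(=O)(=O)C(F)(F)F
Why: A silyl triflate with a hindered pyridine base silylates the secondary and the tertiary hydroxyl in one operation (silyl ether formation) and leaves the stereocentre untouched.

Step 4
Reactants: 5 methyl (3S)-3,5-bis(tert-butyldimethylsilyloxy)-5-methylhexanoate
Product: 6 (3S)-3,5-bis(tert-butyldimethylsilyloxy)-5-methylhexanoic acid
Conditions: LiOH·H2O, THF/MeOH/H2O, rt; 1 M HCl to pH 4, 0 °C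
Reagents that add atoms: lithium hydroxide, [Li+].[OH-]
Why: Hydroxide saponifies the unhindered methyl ester faster than it affects the alkyl silyl ethers, and cold mild acidification keeps them intact (ester hydrolysis).

Step 5
Reactants: 7 malonic acid; 8 2-(trimethylsilyl)ethanol
Product: 9 bis[2-(trimethylsilyl)ethyl] malonate
Conditions: 8 (2.2 equiv in all), DCC (2.1 equiv), MeCN, 0 °C → rt
Reagents that add atoms: 2-(trimethylsilyl)ethanol (the second equivalent of 8), C[Si](C)(C)CCO
Why: Carbodiimide activation esterifies both carboxyl groups of malonic acid, each with one molecule of the primary alcohol, under neutral conditions (carbodiimide esterification), giving an ester that fluoride can later cleave remotely from the carbonyl group.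

Step 6
Reactants: 6 (3S)-3,5-bis(tert-butyldimethylsilyloxy)-5-methylhexanoic acid; 9 bis[2-(trimethylsilyl)ethyl] malonate
Product: 11 bis[2-(trimethylsilyl)ethyl] 2-[(3S)-3,5-bis(tert-butyldimethylsilyloxy)-5-methylhexanoyl]malonate, via acid chloride 10 (not isolated)
Conditions: 1-chloro-N,N,2-trimethylprop-1-en-1-amine, CH2Cl2, 0 °C → rt; then 9, MgCl2, Et3N, MeCN, 0 °C → rt; cold 1 M HCl wash
Reagents that add atoms: none
Why: The acid chloride is formed under neutral conditions and C-acylates the magnesium enolate of the malonate, the acidic product being held as a magnesium chelate that prevents a second acylation (soft-enolisation C-acylation of a malonate with MgCl2 and Et3N).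

Step 7
Reactants: 11 bis[2-(trimethylsilyl)ethyl] 2-[(3S)-3,5-bis(tert-butyldimethylsilyloxy)-5-methylhexanoyl]malonate
Product: 12 bis[2-(trimethylsilyl)ethyl] 2-[(3R)-3,5-bis(tert-butyldimethylsilyloxy)-1-methoxy-5-methylhexylidene]malonate
Conditions: Me3SiCHN2, toluene/MeOH, 0 °C → rt
Reagents that add atoms: (trimethylsilyl)diazomethane, C[Si](C)(C)C=[N+]=[N-]
Why: An acyl malonate is a strongly enolised acid that diazoalkane reagents methylate at the enol oxygen of the ketone (O-methylation with (trimethylsilyl)diazomethane), which fixes the future C2 methoxy group of ring A without touching the carbinol carbon.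

Step 8
Reactants: 12 bis[2-(trimethylsilyl)ethyl] 2-[(3R)-3,5-bis(tert-butyldimethylsilyloxy)-1-methoxy-5-methylhexylidene]malonate
Product: 14 2-(trimethylsilyl)ethyl 5-[(1S)-1,3-bis(tert-butyldimethylsilyloxy)-3-methylbutyl]-4-methoxy-2-oxo-2H-pyran-3-carboxylate, via dienamine 13 (not isolated)
Conditions: t-BuOCH(NMe2)2, toluene, 80 °C; then AcOH/THF/H2O, 40 °C
Reagents that add atoms: tert-butoxybis(dimethylamino)methane, CN(C)C(OC(C)(C)C)N(C)C; water, O
Why: The methylene next to the enol ether carbon is vinylogously acidic and condenses with the amide acetal to a push-pull dienamine, whose mild acid hydrolysis gives a hydroxymethylene group that lactonises onto the cis ester (aminomethylenation and 2-pyrone closure, the standard route from alkylidene malonates to 2-pyrone-3-carboxylates).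

**Ring B fragment**

Step 9
Reactants: 15 2-hydroxy-3-methoxy-5-methylbenzaldehyde
Product: 16 2,3-dihydroxy-5-methylbenzaldehyde
Conditions: BBr3, CH2Cl2, −78 → 0 °C; H2O
Reagents that add atoms: none
Why: BBr3 cleaves the aryl methyl ether through its bromoborane adduct and hydrolysis releases the catechol with the aldehyde unchanged (Lewis-acid ether cleavage).

Step 10
Reactants: 16 2,3-dihydroxy-5-methylbenzaldehyde
Product: 17 2-hydroxy-5-methyl-3-{[2-(trimethylsilyl)ethoxy]methoxy}benzaldehyde
Conditions: NaH (2.2 equiv), DMSO/THF, 0 °C → rt; Me3SiCH2CH2OCH2Cl (1.0 equiv); aq. NH4Cl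
Reagents that add atoms: 2-(trimethylsilyl)ethoxymethyl chloride, C[Si](C)(C)CCOCCl
Why: In the dianion the C2 phenoxide is conjugated with and chelated to the formyl group, so the C3 phenoxide is the more nucleophilic oxygen and takes the single equivalent of alkylating agent, as is known for dianions of 2,3-dihydroxybenzaldehydes (Williamson etherification).

Step 11
Reactants: 17 2-hydroxy-5-methyl-3-{[2-(trimethylsilyl)ethoxy]methoxy}benzaldehyde; 18 trichloroethylene
Product: 20 2-{[(E)-1,2-dichlorovinyl]oxy}-5-methyl-3-{[2-(trimethylsilyl)ethoxy]methoxy}benzaldehyde, via dichloroacetylene 19 (not isolated)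
Conditions: K2CO3, DMF, 70 °C, under N2
Reagents that add atoms: none
Why: Carbonate dehydrochlorinates trichloroethylene to dichloroacetylene, to which the phenoxide adds in anti fashion to give the (E)-dichlorovinyl ether (known vinylation of phenols with trichloroethylene), and the acetal on the neighbouring oxygen cannot migrate.

Step 12
Reactants: 20 2-{[(E)-1,2-dichlorovinyl]oxy}-5-methyl-3-{[2-(trimethylsilyl)ethoxy]methoxy}benzaldehyde
Product: 21 (2-{[(E)-1,2-dichlorovinyl]oxy}-5-methyl-3-{[2-(trimethylsilyl)ethoxy]methoxy}phenyl)methanol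
Conditions: NaBH4, MeOH/THF, 0 °C
Reagents that add atoms: none
Why: Borohydride reduces the aromatic aldehyde to the benzylic alcohol without touching the dichlorovinyl ether or the acetal (hydride reduction).

Step 13
Reactants: 21 (2-{[(E)-1,2-dichlorovinyl]oxy}-5-methyl-3-{[2-(trimethylsilyl)ethoxy]methoxy}phenyl)methanol
Product: 22 tert-butyl[(2-{[(E)-1,2-dichlorovinyl]oxy}-5-methyl-3-{[2-(trimethylsilyl)ethoxy]methoxy}benzyl)oxy]dimethylsilane
Conditions: TBSCl, imidazole, DMF, rt
Reagents that add atoms: tert-butyldimethylsilyl chloride, CC(C)(C)[Si](C)(C)Cl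
Why: The primary benzylic alcohol is the only free hydroxyl and is silylated under imidazole catalysis (silyl ether formation).

Step 14
Reactants: 22 tert-butyl[(2-{[(E)-1,2-dichlorovinyl]oxy}-5-methyl-3-{[2-(trimethylsilyl)ethoxy]methoxy}benzyl)oxy]dimethylsilane
Product: 25 tert-butyl{[2-(ethynyloxy)-5-methyl-3-{[2-(trimethylsilyl)ethoxy]methoxy}benzyl]oxy}dimethylsilane, via chloroethynyl ether 23 (not isolated), via lithium acetylide 24 (not isolated)
Conditions: n-BuLi (2.3 equiv), Et2O, −78 → −40 °C; H2O, −78 °C; used at once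
Reagents that add atoms: none
Why: n-BuLi removes the vinyl proton, chloride is lost to give the chloroalkyne, chlorine–lithium exchange gives the acetylide and cold protonation releases the terminal ynol ether (the dichlorovinyl ether route to ynol ethers).

**Union and release**

Step 15
Reactants: 14 2-(trimethylsilyl)ethyl 5-[(1S)-1,3-bis(tert-butyldimethylsilyloxy)-3-methylbutyl]-4-methoxy-2-oxo-2H-pyran-3-carboxylate; 25 tert-butyl{[2-(ethynyloxy)-5-methyl-3-{[2-(trimethylsilyl)ethoxy]methoxy}benzyl]oxy}dimethylsilane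
Product: 27 2-(trimethylsilyl)ethyl 3-[(1S)-1,3-bis(tert-butyldimethylsilyloxy)-3-methylbutyl]-6-{2-[(tert-butyldimethylsilyloxy)methyl]-4-methyl-6-{[2-(trimethylsilyl)ethoxy]methoxy}phenoxy}-2-methoxybenzoate, via bridged lactone 26 (not isolated)
Conditions: 25 (1.5 equiv), toluene, 110 °C, sealed base-washed tube (xylene, 140 °C if slow)
Reagents that add atoms: none
Why: The pyrone, made electron-poor by the lactone carbonyl and the C3 ester, reacts with the electron-rich alkyne in an inverse-electron-demand [4+2] cycloaddition in which the alkyne CH bonds to pyrone C6 and the aryloxy-bearing carbon to C3, and the bridged lactone 26 then expels CO2 by a retro-[4+2] reaction to give the benzene ring. The closest known reaction type is the thermal cycloaddition–decarboxylation of 3-alkoxycarbonyl-2-pyrones with ynol ethers, ynamines and ketene acetals. Ring A is closed as a six-membered carbocycle by intermolecular [4+2] annulation of a four-carbon and a two-carbon unit, and it is aromatic at once because the alkyne brings the required unsaturation. No stereocentre is formed, and the existing (S)-carbinol carbon is not enolisable and only looks on. The step needs head-to-tail regioselectivity, which is secured by the polarisation of both partners: C6 is the electrophilic terminus of the doubly activated dienyl ester and the alkyne CH is the only nucleophilic carbon of the ynol ether, so the aryloxy group must end up next to the ester. Because an aryl ynol ether has no retro-ene route to a ketene, it can survive the heating that the 4-methoxy-deactivated diene is expected to need.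

Step 16
Reactants: 27 2-(trimethylsilyl)ethyl 3-[(1S)-1,3-bis(tert-butyldimethylsilyloxy)-3-methylbutyl]-6-{2-[(tert-butyldimethylsilyloxy)methyl]-4-methyl-6-{[2-(trimethylsilyl)ethoxy]methoxy}phenoxy}-2-methoxybenzoate
Product: 28 3-[(1S)-1,3-dihydroxy-3-methylbutyl]-6-[2-hydroxy-6-(hydroxymethyl)-4-methylphenoxy]-2-methoxybenzoic acid
Conditions: Bu4NF (excess), ethylenediamine, THF/DMPU, 60 °C; then 0.5 M HCl to pH 3–4, 0 °C
Reagents that add atoms: none
Why: Fluoride attacks each silicon, cleaving the silyl ethers directly and fragmenting the 2-(trimethylsilyl)ethyl ester and the SEM ether with loss of ethylene, so the hindered carboxylate is freed without attack at its carbonyl carbon while ethylenediamine traps the formaldehyde (fluoride-induced desilylation and beta-elimination), and the basic medium leaves the benzylic carbinol centre unchanged.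

**Compound list**

1 | methyl acetoacetate | CC(=O)CC(=O)OC | starting material
2 | acetone | CC(C)=O | starting material
3 | methyl 5-hydroxy-5-methyl-3-oxohexanoate | COC(=O)CC(=O)CC(C)(C)O | intermediate
4 | methyl (3S)-3,5-dihydroxy-5-methylhexanoate | COC(=O)C[C@@H](O)CC(C)(C)O | intermediate
5 | methyl (3S)-3,5-bis(tert-butyldimethylsilyloxy)-5-methylhexanoate | COC(=O)C[C@@H](O[Si](C)(C)C(C)(C)C)CC(C)(C)O[Si](C)(C)C(C)(C)C | intermediate
6 | (3S)-3,5-bis(tert-butyldimethylsilyloxy)-5-methylhexanoic acid | OC(=O)C[C@@H](O[Si](C)(C)C(C)(C)C)CC(C)(C)O[Si](C)(C)C(C)(C)C | intermediate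
7 | malonic acid | OC(=O)CC(=O)O | starting material
8 | 2-(trimethylsilyl)ethanol | C[Si](C)(C)CCO | starting material
9 | bis[2-(trimethylsilyl)ethyl] malonate | C[Si](C)(C)CCOC(=O)CC(=O)OCC[Si](C)(C)C | intermediate
10 | (3S)-3,5-bis(tert-butyldimethylsilyloxy)-5-methylhexanoyl chloride (not isolated) | ClC(=O)C[C@@H](O[Si](C)(C)C(C)(C)C)CC(C)(C)O[Si](C)(C)C(C)(C)C | intermediate
11 | bis[2-(trimethylsilyl)ethyl] 2-[(3S)-3,5-bis(tert-butyldimethylsilyloxy)-5-methylhexanoyl]malonate (keto tautomer drawn) | C[Si](C)(C)CCOC(=O)C(C(=O)OCC[Si](C)(C)C)C(=O)C[C@@H](O[Si](C)(C)C(C)(C)C)CC(C)(C)O[Si](C)(C)C(C)(C)C | intermediate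
12 | bis[2-(trimethylsilyl)ethyl] 2-[(3R)-3,5-bis(tert-butyldimethylsilyloxy)-1-methoxy-5-methylhexylidene]malonate | C[Si](C)(C)CCOC(=O)C(C(=O)OCC[Si](C)(C)C)=C(OC)C[C@@H](O[Si](C)(C)C(C)(C)C)CC(C)(C)O[Si](C)(C)C(C)(C)C | intermediate
13 | bis[2-(trimethylsilyl)ethyl] 2-[(3S)-3,5-bis(tert-butyldimethylsilyloxy)-2-(dimethylaminomethylene)-1-methoxy-5-methylhexylidene]malonate (not isolated; enamine geometry not fixed) | C[Si](C)(C)CCOC(=O)C(C(=O)OCC[Si](C)(C)C)=C(OC)C(=CN(C)C)[C@@H](O[Si](C)(C)C(C)(C)C)CC(C)(C)O[Si](C)(C)C(C)(C)C | intermediate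
14 | 2-(trimethylsilyl)ethyl 5-[(1S)-1,3-bis(tert-butyldimethylsilyloxy)-3-methylbutyl]-4-methoxy-2-oxo-2H-pyran-3-carboxylate | C[Si](C)(C)CCOC(=O)C1=C(OC)C([C@@H](O[Si](C)(C)C(C)(C)C)CC(C)(C)O[Si](C)(C)C(C)(C)C)=COC1=O | intermediate
15 | 2-hydroxy-3-methoxy-5-methylbenzaldehyde | COc1cc(C)cc(C=O)c1O | starting material
16 | 2,3-dihydroxy-5-methylbenzaldehyde | Cc1cc(O)c(O)c(C=O)c1 | intermediate
17 | 2-hydroxy-5-methyl-3-{[2-(trimethylsilyl)ethoxy]methoxy}benzaldehyde | Cc1cc(OCOCC[Si](C)(C)C)c(O)c(C=O)c1 | intermediate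
18 | trichloroethylene | ClC=C(Cl)Cl | starting material
19 | dichloroacetylene (not isolated) | ClC#CCl | intermediate
20 | 2-{[(E)-1,2-dichlorovinyl]oxy}-5-methyl-3-{[2-(trimethylsilyl)ethoxy]methoxy}benzaldehyde | Cc1cc(OCOCC[Si](C)(C)C)c(O/C(Cl)=C\Cl)c(C=O)c1 | intermediate
21 | (2-{[(E)-1,2-dichlorovinyl]oxy}-5-methyl-3-{[2-(trimethylsilyl)ethoxy]methoxy}phenyl)methanol | Cc1cc(OCOCC[Si](C)(C)C)c(O/C(Cl)=C\Cl)c(CO)c1 | intermediate
22 | tert-butyl[(2-{[(E)-1,2-dichlorovinyl]oxy}-5-methyl-3-{[2-(trimethylsilyl)ethoxy]methoxy}benzyl)oxy]dimethylsilane | Cc1cc(OCOCC[Si](C)(C)C)c(O/C(Cl)=C\Cl)c(CO[Si](C)(C)C(C)(C)C)c1 | intermediate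
23 | ring B aryl chloroethynyl ether (not isolated) | ClC#COc1c(OCOCC[Si](C)(C)C)cc(C)cc1CO[Si](C)(C)C(C)(C)C | intermediate
24 | lithium acetylide of the ring B ynol ether (not isolated) | [Li]C#COc1c(OCOCC[Si](C)(C)C)cc(C)cc1CO[Si](C)(C)C(C)(C)C | intermediate
25 | tert-butyl{[2-(ethynyloxy)-5-methyl-3-{[2-(trimethylsilyl)ethoxy]methoxy}benzyl]oxy}dimethylsilane (ring B aryloxyacetylene) | C#COc1c(OCOCC[Si](C)(C)C)cc(C)cc1CO[Si](C)(C)C(C)(C)C | intermediate
26 | 2-oxabicyclo[2.2.2]octa-5,7-dien-3-one cycloadduct of 14 and 25 (not isolated; bridgeheads undefined, both isomers give 27) | O=C1OC2C=C(Oc3c(OCOCC[Si](C)(C)C)cc(C)cc3CO[Si](C)(C)C(C)(C)C)C1(C(=O)OCC[Si](C)(C)C)C(OC)=C2[C@@H](O[Si](C)(C)C(C)(C)C)CC(C)(C)O[Si](C)(C)C(C)(C)C | intermediate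
27 | 2-(trimethylsilyl)ethyl 3-[(1S)-1,3-bis(tert-butyldimethylsilyloxy)-3-methylbutyl]-6-{2-[(tert-butyldimethylsilyloxy)methyl]-4-methyl-6-{[2-(trimethylsilyl)ethoxy]methoxy}phenoxy}-2-methoxybenzoate | C[Si](C)(C)CCOC(=O)c1c(OC)c([C@@H](O[Si](C)(C)C(C)(C)C)CC(C)(C)O[Si](C)(C)C(C)(C)C)ccc1Oc1c(OCOCC[Si](C)(C)C)cc(C)cc1CO[Si](C)(C)C(C)(C)C | intermediate
28 | 3-[(1S)-1,3-dihydroxy-3-methylbutyl]-6-[2-hydroxy-6-(hydroxymethyl)-4-methylphenoxy]-2-methoxybenzoic acid | COc1c([C@@H](O)CC(C)(C)O)ccc(Oc2c(O)cc(C)cc2CO)c1C(=O)O | target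

**Count and risks**

Total steps: 16. Longest linear sequence: 9 steps (steps 1–4, 6–8, 15, 16).

Steps most likely to fail:

1. Step 15. The 4-methoxy group and the branched C5 substituent make the pyrone a sluggish diene, so at the required temperature the terminal ynol ether may oligomerise or be hydrated faster than it cycloadds. The fallback sets out from 25 and comes back at 27. Compound 25 would be treated with 4-nitrophenol (CH2Cl2, rt), which adds across the electron-rich triple bond to give the mixed ketene acetal 1-(ring B aryloxy)-1-(4-nitrophenoxy)ethene F1, a thermally robust two-carbon partner. Heating F1 with 14 (xylene, 130–140 °C, 2,6-lutidine) should give the bridged lactone adduct F2 in the ketene acetal variant of the same cycloaddition. Loss of CO2 from F2 should give the 6,6-bis(aryloxy)cyclohexa-1,3-diene F3. Elimination of 4-nitrophenol, by far the better leaving group of the two aryloxides, should then aromatise F3 to 27 with unchanged regiochemistry.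

2. Step 8. The carbanionic intermediate formed next to the silyloxy-bearing carbon at 80 °C may expel silanolate (beta-elimination to a triene), or the secondary silyl ether may be lost during the acidic ring closure. The fallback sets out from 11 and comes back at 14. Compound 11 would be converted to its dianion with LiN(iPr)2 (THF, −78 °C), a temperature at which beta-silyloxy enolates are expected to persist, and formylated at the carbon next to the ketone with HCO2Me. Quenching with AcOH should give the hydroxymethylene acyl malonate F4, which should lactonise on brief warming to the 4-hydroxy-2-pyrone F5. O-Methylation of F5 with Me2SO4 and K2CO3 in acetone, the usual way to 4-methoxy-2-pyrones, should give 14.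

3. Step 16. Cleavage of the aryl SEM ether by fluoride may stall after the silyl ethers and the ester are gone, or released formaldehyde may hydroxymethylate the electron-rich ring B. The fallback sets out from 27 and comes back at 28. The acetal would be removed first with MgBr2·OEt2 in Et2O/MeNO2 at rt, conditions that leave silyl ethers in place, to give the ring B phenol F6. Bu4NF in THF at rt to 40 °C then only has to cleave the three silyl ethers and the 2-(trimethylsilyl)ethyl ester of F6, which should give 28 after the same mild acidification.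

Further compounds
F1 | step 15 | 1-{2-[(tert-butyldimethylsilyloxy)methyl]-4-methyl-6-{[2-(trimethylsilyl)ethoxy]methoxy}phenoxy}-1-(4-nitrophenoxy)ethene | C=C(Oc1ccc(cc1)[N+](=O)[O-])Oc1c(OCOCC[Si](C)(C)C)cc(C)cc1CO[Si](C)(C)C(C)(C)C
F2 | step 15 | 2-oxabicyclo[2.2.2]oct-7-en-3-one cycloadduct of 14 and F1 (bridgeheads undefined) | O=C1OC2CC(Oc3ccc(cc3)[N+](=O)[O-])(Oc3c(OCOCC[Si](C)(C)C)cc(C)cc3CO[Si](C)(C)C(C)(C)C)C1(C(=O)OCC[Si](C)(C)C)C(OC)=C2[C@@H](O[Si](C)(C)C(C)(C)C)CC(C)(C)O[Si](C)(C)C(C)(C)C
F3 | step 15 | 2-(trimethylsilyl)ethyl 6-(ring B aryloxy)-6-(4-nitrophenoxy)-3-[(1S)-1,3-bis(tert-butyldimethylsilyloxy)-3-methylbutyl]-2-methoxycyclohexa-1,3-diene-1-carboxylate | C[Si](C)(C)CCOC(=O)C1=C(OC)C([C@@H](O[Si](C)(C)C(C)(C)C)CC(C)(C)O[Si](C)(C)C(C)(C)C)=CCC1(Oc1ccc(cc1)[N+](=O)[O-])Oc1c(OCOCC[Si](C)(C)C)cc(C)cc1CO[Si](C)(C)C(C)(C)C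
F4 | step 8 | bis[2-(trimethylsilyl)ethyl] 2-[(3S)-3,5-bis(tert-butyldimethylsilyloxy)-2-(hydroxymethylene)-5-methylhexanoyl]malonate | C[Si](C)(C)CCOC(=O)C(C(=O)OCC[Si](C)(C)C)C(=O)C(=CO)[C@@H](O[Si](C)(C)C(C)(C)C)CC(C)(C)O[Si](C)(C)C(C)(C)C
F5 | step 8 | 2-(trimethylsilyl)ethyl 5-[(1S)-1,3-bis(tert-butyldimethylsilyloxy)-3-methylbutyl]-4-hydroxy-2-oxo-2H-pyran-3-carboxylate | C[Si](C)(C)CCOC(=O)C1=C(O)C([C@@H](O[Si](C)(C)C(C)(C)C)CC(C)(C)O[Si](C)(C)C(C)(C)C)=COC1=O
F6 | step 16 | 2-(trimethylsilyl)ethyl 3-[(1S)-1,3-bis(tert-butyldimethylsilyloxy)-3-methylbutyl]-6-{2-[(tert-butyldimethylsilyloxy)methyl]-6-hydroxy-4-methylphenoxy}-2-methoxybenzoate | C[Si](C)(C)CCOC(=O)c1c(OC)c([C@@H](O[Si](C)(C)C(C)(C)C)CC(C)(C)O[Si](C)(C)C(C)(C)C)ccc1Oc1c(O)cc(C)cc1CO[Si](C)(C)C(C)(C)C
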